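**Retrosynthetic overview**
- The C2–aryl bond and the 2S centre are made last, by enantioselective conjugate arylation of a fully substituted 5,7-dihydroxychromone with 4-hydroxyphenylboronic acid.
- The chromone comes from three pieces joined in one pot: a β-keto ester (carries the prenyl chain), 3-ethoxyacryloyl chloride and a chiral γ-lactone. Ring C (4-pyranone) closes first; ring A is then built on it by a Claisen–Dieckmann sequence (lactone C=O becomes C7, lactone α-carbon C6, ester carbon C5).
- O1 is bound to C8a before ring A exists, so prenyl must end at C8 and the hydroxyalkenyl chain at C6. No protecting groups are needed, and lactone opening releases the free (R)-carbinol.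
- The lactone comes from methyl 5-methyl-4-oxohex-5-enoate by CBS reduction (sets R). The β-keto ester comes from the methyl acetoacetate dianion and prenyl bromide.
- Ring order: C, then A, in the same operation; ring B arrives preformed.

Assumption: a telescoped one-pot sequence counts as one step; 3-ethoxyacryloyl chloride, isopropenylmagnesium bromide solution and 4-hydroxyphenylboronic acid are bought. None of the steps has been run; the route is a proposal.

**Route**

Step 1
Reactants: 1 methyl acetoacetate; 2 prenyl bromide (1-bromo-3-methylbut-2-ene)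
Product: 3 methyl 7-methyl-3-oxooct-6-enoate
Conditions: LiN(i-Pr)2 (2.2 equiv), THF, 0 °C; then 2, 0 °C → rt; aq HCl work-up
Reagents that add atoms: none
Why: The acetoacetate dianion reacts at its more basic terminal carbon in an SN2 alkylation with the allylic bromide (Weiler dianion alkylation); no stereocentre is formed.

Step 2
Reactants: 4 methyl 4-chloro-4-oxobutanoate; 5 isopropenylmagnesium bromide (prop-1-en-2-ylmagnesium bromide, THF solution)
Product: 6 methyl 5-methyl-4-oxohex-5-enoate
Conditions: CuI (5 mol %), THF, −78 °C, 5 added slowly to 4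
Reagents that add atoms: none
Why: Copper-catalysed acylation of a Grignard reagent by an acid chloride is much faster at −78 °C than attack on the ester or on the ketone formed; no stereocentre is formed.

Step 3
Reactants: 6 methyl 5-methyl-4-oxohex-5-enoate
Product: 8 (5R)-5-(prop-1-en-2-yl)oxolan-2-one, via hydroxy ester 7 (not isolated)
Conditions: (S)-Me-CBS (10 mol %), catecholborane, toluene, −78 °C; then PPTS (cat.), 60 °C
Reagents that add atoms: none
Why: Corey–Bakshi–Shibata reduction with the isopropenyl group in the large-group position gives the (R)-alcohol with the (S)-catalyst (same sense as acetophenone to (R)-1-phenylethanol), catecholborane avoids hydroboration of the alkene, and acid-catalysed lactonisation leaves the new centre untouched.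

Step 4
Reactants: 3 methyl 7-methyl-3-oxooct-6-enoate; 9 (2E)-3-ethoxyprop-2-enoyl chloride; 8 (5R)-5-(prop-1-en-2-yl)oxolan-2-one
Product: 13 5,7-dihydroxy-6-[(2R)-2-hydroxy-3-methylbut-3-en-1-yl]-8-(3-methylbut-2-en-1-yl)-4H-chromen-4-one, via C-acylated keto ester 10 (not isolated), via pyranone ester 11 (not isolated), via keto alcohol 12 (not isolated)
Conditions: MgCl2, Et3N, THF, 0 → 45 °C; then LiN(SiMe3)2 (6 equiv), 8, −78 → 45 °C (same flask); aq HCl work-up
Reagents that add atoms: none
Why: Proposed new method: soft-enolisation C-acylation (Rathke type) gives tricarbonyl 10, whose ketone enol oxygen closes 6-endo on the β-ethoxyenone with loss of ethanol to form ring C, which fixes O1 to C8a before ring A exists so the 6/8 pattern cannot scramble; the vinylogous anion of 11 at its 2-alkyl CH2 is then acylated by the lactone carbonyl (which becomes C7 and frees the side-chain alkoxide), and the resulting 2-(2-oxoalkyl) ester 12 undergoes Claisen (Dieckmann) closure of C6 onto the ester carbon (C5) driven by aromatisation to form ring A; the closest known types are the Staunton–Weinreb toluate-anion annulation and the base cyclisation of 2-(2-oxoalkyl)benzoates to naphthalene-1,3-diols; no stereocentre is formed and the lactone-derived centre has no acidic hydrogen.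

Step 5
Reactants: 13 5,7-dihydroxy-6-[(2R)-2-hydroxy-3-methylbut-3-en-1-yl]-8-(3-methylbut-2-en-1-yl)-4H-chromen-4-one; 14 4-hydroxyphenylboronic acid
Product: 15 (2S)-5,7-dihydroxy-2-(4-hydroxyphenyl)-6-[(2R)-2-hydroxy-3-methylbut-3-en-1-yl]-8-(3-methylbut-2-en-1-yl)-2,3-dihydro-4H-chromen-4-one
Conditions: Pd(OCOCF3)2 (10 mol %), (R)-t-BuPyOx (12 mol %), NH4PF6 (30 mol %), H2O (5 equiv), ClCH2CH2Cl, 60 °C, argon
Reagents that add atoms: none
Why: Enantioselective conjugate addition of an arylboronic acid to a chromone with a cationic divalent palladium–pyridine-oxazoline catalyst: the aryl group is delivered to C2 on the face set by the ligand (by the facial model that gives (R)-3-aryl-3-methylcyclohexanones with the (S)-ligand, the (S)-ligand should give 2R flavanones, so (R)-t-BuPyOx is chosen for 2S; this sense is inferred, not recalled for chromones), and protonation of the palladium enolate closes the cycle without base, so the flavanone is neither opened nor racemised.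

**Compound list**

1 | methyl acetoacetate | COC(=O)CC(C)=O | starting material
2 | prenyl bromide (1-bromo-3-methylbut-2-ene) | CC(C)=CCBr | starting material
3 | methyl 7-methyl-3-oxooct-6-enoate | COC(=O)CC(=O)CCC=C(C)C | intermediate
4 | methyl 4-chloro-4-oxobutanoate | COC(=O)CCC(Cl)=O | starting material
5 | isopropenylmagnesium bromide | CC(=C)[Mg]Br | starting material
6 | methyl 5-methyl-4-oxohex-5-enoate | COC(=O)CCC(=O)C(C)=C | intermediate
7 | methyl (4R)-4-hydroxy-5-methylhex-5-enoate | COC(=O)CC[C@@H](O)C(C)=C | intermediate
8 | (5R)-5-(prop-1-en-2-yl)oxolan-2-one | C=C(C)[C@H]1CCC(=O)O1 | intermediate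
9 | (2E)-3-ethoxyprop-2-enoyl chloride | CCO/C=C/C(Cl)=O | starting material
10 | methyl 2-[(2E)-3-ethoxyprop-2-enoyl]-7-methyl-3-oxooct-6-enoate | CCO/C=C/C(=O)C(C(=O)OC)C(=O)CCC=C(C)C | intermediate
11 | methyl 2-(4-methylpent-3-en-1-yl)-4-oxo-4H-pyran-3-carboxylate | COC(=O)C1=C(CCC=C(C)C)OC=CC1=O | intermediate
12 | methyl 2-[(9R)-9-hydroxy-2,10-dimethyl-6-oxoundeca-2,10-dien-5-yl]-4-oxo-4H-pyran-3-carboxylate | COC(=O)C1=C(C(CC=C(C)C)C(=O)CC[C@@H](O)C(C)=C)OC=CC1=O | intermediate
13 | 5,7-dihydroxy-6-[(2R)-2-hydroxy-3-methylbut-3-en-1-yl]-8-(3-methylbut-2-en-1-yl)-4H-chromen-4-one | C=C(C)[C@H](O)Cc1c(O)c(CC=C(C)C)c2c(c1O)C(=O)C=CO2 | intermediate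
14 | 4-hydroxyphenylboronic acid | OB(O)c1ccc(O)cc1 | starting material
15 | (2S)-5,7-dihydroxy-2-(4-hydroxyphenyl)-6-[(2R)-2-hydroxy-3-methylbut-3-en-1-yl]-8-(3-methylbut-2-en-1-yl)-2,3-dihydro-4H-chromen-4-one | C=C(C)[C@H](O)Cc1c(O)c(CC=C(C)C)c2c(c1O)C(=O)C[C@@H](c1ccc(O)cc1)O2 | target

**Totals**

Total step count: 5. Longest linear sequence: 4 (steps 2, 3, 4, 5).

**Steps most likely to fail**

Step 4. The one-pot joins a soft-enolisation acylation to a strong-base annulation. The main risks are:
- the anion of 11 may add to neutral 11 at its free pyranone CH;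
- the stabilised anion may acylate the lactone only slowly;
- intermediate 12 may close through oxygen to an enol lactone instead of through C6;
- methoxide may open the finished chromone and let it reclose on the other oxygen.

Fallback, setting out from 3 and 8 and coming back at 13: stop after the first stage and isolate pyranone ester 11, completing its ring closure with TsOH in toluene. Open lactone 8 with MeNH(OMe)·HCl and i-PrMgCl to the hydroxy Weinreb amide (4R)-4-hydroxy-N-methoxy-N,5-dimethylhex-5-enamide F1, a stronger acyl donor whose addition does not revert. Form the lithium anion of 11 by inverse addition to LiN(SiMe3)2 at −78 °C and add it to the lithium alkoxide of F1 to obtain keto alcohol 12 as an isolated compound. Close ring A in a separate Claisen step (NaOMe, MeOH, 50 °C, short time) to rejoin the route at 13.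

Step 5. The substrate carries two free phenols, an ortho-prenyl phenol that divalent palladium can cyclise, and two alkenes open to Heck-type insertion; a 5,7-dihydroxychromone is also a weak acceptor, and the ligand sense should be confirmed on a model chromone.

Fallback, setting out from 13 and coming back at 15: silylate 13 with TBSCl and imidazole in DMF to 5-hydroxy-7-(tert-butyldimethylsilyloxy)-6-[(2R)-2-(tert-butyldimethylsilyloxy)-3-methylbut-3-en-1-yl]-8-(3-methylbut-2-en-1-yl)-4H-chromen-4-one F2, in which the chelated 5-OH stays free. Transfer the aryl group from bought 4-(tert-butyldimethylsilyloxy)phenylboronic acid with a monovalent rhodium catalyst, Rh(acac)(C2H4)2 and a chiral diene or BINAP-type ligand of the enantiomer that gives 2S, in dioxane/H2O. This gives (2S)-5-hydroxy-7-(tert-butyldimethylsilyloxy)-2-[4-(tert-butyldimethylsilyloxy)phenyl]-6-[(2R)-2-(tert-butyldimethylsilyloxy)-3-methylbut-3-en-1-yl]-8-(3-methylbut-2-en-1-yl)-2,3-dihydro-4H-chromen-4-one F3. Remove the three silyl groups with HF·pyridine in THF at 0 °C to reach 15.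

Step 2. The product is a polymerisable isopropenyl ketone formed in the presence of an organocopper species, so over-addition and conjugate addition can compete.

Fallback, setting out from 4 and coming back at 6: convert 4 with MeNH(OMe)·HCl and pyridine in CH2Cl2 into the Weinreb amide methyl 4-[methoxy(methyl)amino]-4-oxobutanoate F4, then add 5 at −20 °C. The magnesium chelate holds until the acidic quench and releases 6 only then, so no enone is exposed to the Grignard reagent.

**Further compounds**

F1 | step 4 | (4R)-4-hydroxy-N-methoxy-N,5-dimethylhex-5-enamide | CON(C)C(=O)CC[C@@H](O)C(C)=C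
F2 | step 5 | 5-hydroxy-7-(tert-butyldimethylsilyloxy)-6-[(2R)-2-(tert-butyldimethylsilyloxy)-3-methylbut-3-en-1-yl]-8-(3-methylbut-2-en-1-yl)-4H-chromen-4-one | C=C(C)[C@H](O[Si](C)(C)C(C)(C)C)Cc1c(O[Si](C)(C)C(C)(C)C)c(CC=C(C)C)c2c(c1O)C(=O)C=CO2
F3 | step 5 | (2S)-5-hydroxy-7-(tert-butyldimethylsilyloxy)-2-[4-(tert-butyldimethylsilyloxy)phenyl]-6-[(2R)-2-(tert-butyldimethylsilyloxy)-3-methylbut-3-en-1-yl]-8-(3-methylbut-2-en-1-yl)-2,3-dihydro-4H-chromen-4-one | C=C(C)[C@H](O[Si](C)(C)C(C)(C)C)Cc1c(O[Si](C)(C)C(C)(C)C)c(CC=C(C)C)c2c(c1O)C(=O)C[C@@H](c1ccc(O[Si](C)(C)C(C)(C)C)cc1)O2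
F4 | step 2 | methyl 4-[methoxy(methyl)amino]-4-oxobutanoate | CON(C)C(=O)CCC(=O)OC
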